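**Strategy.** Everything rests on disconnecting the two ether C–O bonds at the vicinal, anti-configured carbons C2 and C3 that the tetrahydrofuran (O, C2, C1, C10, C9) and the oxepane (O, C3, C2, C1, C14, C15, C16) share; C16 is primary. In one basic operation the C9 alkoxide opens a (2R,3S)-epoxide at C2 with inversion (5-exo) and the released C3 alkoxide displaces the C16 mesylate (7-exo), so the key step builds both rings and fixes C2 and C3. Its precursor is a single cyclohexane with cis C1 and C10 arms (Z-derived epoxide; free methallyl carbinol), a trans C14 arm ending in CH2OMs, and benzyl ethers on O4 and O11. The oxonane is closed later by metathesis.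

Key step: step 23

Remark: locants follow the target (C1–C16; C19 = exocyclic methylene carbon); PMB = 4-methoxybenzyl, Bn = benzyl, TBDPS = tert-butyldiphenylsilyl, Ms = methanesulfonyl. Assumption: the C6 (and C7) configuration of the transient or fallback compounds 36, 37, F4, F5 and F6 does not reach the target and is left open in their SMILES.

Step 1
Reactants: 1 (R)-4-benzyl-1,3-oxazolidin-2-one; 2 diethylphosphonoacetic acid
Product: 3 (R)-4-benzyl-3-[(diethoxyphosphoryl)acetyl]-1,3-oxazolidin-2-one
Conditions: DCC, DMAP (cat.), CH2Cl2, 0 °C → rt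
Reagents that add atoms: none
Why: Carbodiimide/DMAP N-acylation of the oxazolidinone with the free acid should give the auxiliary-bearing phosphonate for step 4 without touching the stereocentre.

Step 2
Reactants: 4 methyl (S)-3-hydroxy-2-methylpropanoate
Product: 5 methyl (S)-3-(TBDPS-oxy)-2-methylpropanoate
Conditions: TBDPSCl, imidazole, DMF, rt
Reagents that add atoms: tert-butyl(chloro)diphenylsilane, CC(C)(C)[Si](Cl)(c1ccccc1)c1ccccc1
Why: Imidazole-mediated silylation of the primary alcohol installs a robust silyl ether on the future O16; the stereocentre (future C15) is not involved.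

Step 3
Reactants: 5 methyl (S)-3-(TBDPS-oxy)-2-methylpropanoate
Product: 6 (S)-3-(TBDPS-oxy)-2-methylpropanal
Conditions: DIBAL-H (1.05 equiv), CH2Cl2, −78 °C; aq. sodium potassium tartrate
Reagents that add atoms: none
Why: Partial DIBAL-H reduction stops at the aldehyde because the tetrahedral aluminium hemiacetal survives at −78 °C, and the cold non-basic conditions should keep the α-stereocentre.

Step 4
Reactants: 3 (R)-4-benzyl-3-[(diethoxyphosphoryl)acetyl]-1,3-oxazolidin-2-one; 6 (S)-3-(TBDPS-oxy)-2-methylpropanal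
Product: 7 (R)-4-benzyl-3-[(2E,4R)-4-methyl-5-(TBDPS-oxy)pent-2-enoyl]-1,3-oxazolidin-2-one
Conditions: LiCl, i-Pr2NEt, MeCN, rt
Reagents that add atoms: none
Why: Horner–Wadsworth–Emmons olefination under Masamune–Roush conditions should give the E-enoyl imide (future C1=C14) with a base too weak to epimerise the α-branched aldehyde.

Step 5
Reactants: 8 methacrolein
Product: 9 ethyl (2E)-4-methylpenta-2,4-dienoate
Conditions: Ph3P=CHCO2Et, CH2Cl2, rt
Reagents that add atoms: ethyl (triphenylphosphoranylidene)acetate, CCOC(=O)C=P(c1ccccc1)(c1ccccc1)c1ccccc1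
Why: Wittig olefination with a stabilised ylide should give the E-dienoate selectively.

Step 6
Reactants: 9 ethyl (2E)-4-methylpenta-2,4-dienoate
Product: 10 (2E)-4-methylpenta-2,4-dien-1-ol
Conditions: DIBAL-H (2.2 equiv), Et2O, −78 → 0 °C
Reagents that add atoms: none
Why: DIBAL-H reduces the conjugated ester in 1,2-fashion to the dienol without touching the diene.

Step 7
Reactants: 10 (2E)-4-methylpenta-2,4-dien-1-ol
Product: 11 (2E)-4-methylpenta-2,4-dien-1-yl 4-methoxybenzyl ether
Conditions: NaH, PMBCl, Bu4NI (cat.), THF–DMF, 0 °C → rt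
Reagents that add atoms: 4-methoxybenzyl chloride, COc1ccc(CCl)cc1
Why: Williamson etherification caps the future O9 as a PMB ether, which can later be removed oxidatively in the presence of benzyl ethers, an epoxide and a mesylate.

Step 8
Reactants: 7 (R)-4-benzyl-3-[(2E,4R)-4-methyl-5-(TBDPS-oxy)pent-2-enoyl]-1,3-oxazolidin-2-one; 11 (2E)-4-methylpenta-2,4-dien-1-yl 4-methoxybenzyl ether
Product: 12 cyclohexene imide [C11=C12(CH3); C1–C(=O)–oxazolidinone; C10–CH2OPMB cis to the C1 acyl group; C14–CH(CH3)CH2OTBDPS trans to it]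
Conditions: Et2AlCl (1.6 equiv), CH2Cl2, −40 → −20 °C, 11 in excess
Reagents that add atoms: none
Why: Auxiliary-controlled Lewis-acid Diels–Alder reaction: the diene should add to the chelated s-cis imide on the face opposite the benzyl group (setting C1 and C14, trans from the E-dienophile), the endo transition state should place the C10 arm cis to the C1 acyl group, and the 1-alkyl/3-methyl diene directs the C1–C10 and C13–C14 bonds.

Step 9
Reactants: 12 cyclohexene imide
Product: 13 cyclohexene C2 alcohol (C1–CH2OH)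
Conditions: LiBH4, MeOH (1 equiv), THF, 0 °C
Reagents that add atoms: none
Why: Reductive cleavage of the N-acyl oxazolidinone gives the primary alcohol and returns the auxiliary, with the silyl and PMB ethers inert.

Step 10
Reactants: 13 cyclohexene C2 alcohol
Product: 15 C2,C11-diol (C12 methyl cis to the C10 arm, C11–OH trans to both), via C11 alkylborane 14 (not isolated)
Conditions: BH3·THF (3 equiv), THF, 0 °C → rt; then 3 M NaOH, 30% H2O2, 0 °C
Reagents that add atoms: borane (THF complex; boron of 14 only), B; hydrogen peroxide, OO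
Why: Hydroboration–oxidation adds H and B syn and anti-Markovnikov from the face opposite the pseudo-axial C10 arm, which should set C12 correctly; C11–OH comes out epimeric and is corrected in steps 11 and 13.

Step 11
Reactants: 15 C2,C11-diol
Product: 16 C11-keto C2-aldehyde
Conditions: Dess–Martin periodinane, pyridine, CH2Cl2, 0 °C → rt
Reagents that add atoms: none
Why: Dess–Martin oxidation converts both alcohols under non-basic conditions, so the α-stereocentres C1, C10 and C12 should survive; the product is used crude.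

Step 12
Reactants: 16 C11-keto C2-aldehyde
Product: 17 C11-keto methyl (Z)-enoate [C1–CH=C(CH3)CO2Me, C1 and CO2Me cis]
Conditions: (CF3CH2O)2P(O)CH(CH3)CO2Me (slight excess over base), KHMDS, 18-crown-6, THF, −78 °C
Reagents that add atoms: methyl 2-[bis(2,2,2-trifluoroethoxy)phosphoryl]propanoate, COC(=O)C(C)P(=O)(OCC(F)(F)F)OCC(F)(F)F
Why: Still–Gennari olefination should give the Z-trisubstituted enoate (C2=C3) at the aldehyde only, since the flanked ketone is inert at −78 °C and the absence of free base avoids C1 epimerisation and β-elimination of the PMB ether.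

Step 13
Reactants: 17 C11-keto methyl (Z)-enoate
Product: 18 C11 alcohol (OH cis to the C10 arm and the C12 methyl)
Conditions: LiBH(s-Bu)3 (1.2 equiv), THF, −78 °C; then H2O
Reagents that add atoms: none
Why: The bulky hydride should attack the ketone from the face opposite the two cis α-substituents to give the all-cis C11 alcohol, while the α,β-disubstituted enoate resists conjugate reduction at −78 °C.

Step 14
Reactants: 18 C11 alcohol
Product: 19 C11 benzyl ether
Conditions: 2-benzyloxy-1-methylpyridinium triflate, MgO, PhCF3, 85 °C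
Reagents that add atoms: 2-benzyloxy-1-methylpyridinium trifluoromethanesulfonate, C[n+]1ccccc1OCc1ccccc1.[O-]S(=O)(=O)C(F)(F)F
Why: Neutral thermal benzyl transfer protects the hindered alcohol without acid or base, so the PMB ether, the Z-enoate and the 1,3-cis relation of O11 to the enoate arm (oxa-Michael risk) are not disturbed.

Step 15
Reactants: 19 C11 benzyl ether
Product: 20 Z-allylic alcohol (C4–OH)
Conditions: DIBAL-H (2.5 equiv), CH2Cl2, −78 °C
Reagents that add atoms: none
Why: DIBAL-H 1,2-reduction of the enoate gives the Z-allylic alcohol with the alkene geometry retained.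

Step 16
Reactants: 20 Z-allylic alcohol
Product: 21 (2R,3S)-epoxy alcohol
Conditions: Ti(Oi-Pr)4 (1.0 equiv), L-(+)-diethyl tartrate (1.2 equiv), t-BuOOH, 4 Å MS, CH2Cl2, −20 °C
Reagents that add atoms: tert-butyl hydroperoxide, CC(C)(C)OO
Why: Sharpless asymmetric epoxidation with the L-(+)-tartrate should deliver oxygen to the face that gives the (2R,3S) cis-epoxide (C1 and C4 cis), and stoichiometric titanium–tartrate is used because Z-allylic alcohols with a branched substituent react slowly.

Step 17
Reactants: 21 (2R,3S)-epoxy alcohol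
Product: 22 fully protected epoxide (C4–OBn, C11–OBn, C9–OPMB, C16–OTBDPS)
Conditions: NaH, BnBr, Bu4NI (cat.), THF–DMF, 0 °C
Reagents that add atoms: benzyl bromide, BrCc1ccccc1
Why: Williamson benzylation of the primary epoxy alcohol in an aprotic medium at 0 °C should outrun Payne rearrangement and puts a non-migrating group on O4.

Step 18
Reactants: 22 fully protected epoxide
Product: 23 C16 primary alcohol
Conditions: TBAF, THF, 0 °C → rt
Reagents that add atoms: none
Why: Fluoride desilylation frees only O16, since the benzyl and PMB ethers and the epoxide are stable to fluoride.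

Step 19
Reactants: 23 C16 primary alcohol
Product: 24 C16 mesylate
Conditions: MsCl, Et3N, CH2Cl2, 0 °C
Reagents that add atoms: methanesulfonyl chloride, CS(=O)(=O)Cl
Why: Sulfonylation of the only free hydroxyl installs the leaving group before the C9 carbinol exists, so no chemoselective mesylation is needed later.

Step 20
Reactants: 24 C16 mesylate
Product: 25 C9 primary alcohol
Conditions: DDQ, CH2Cl2–pH 7 buffer, 0 °C
Reagents that add atoms: none
Why: Oxidative PMB cleavage with DDQ is selective over benzyl ethers, and the buffer protects the acid-sensitive trisubstituted epoxide.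

Step 21
Reactants: 25 C9 primary alcohol
Product: 26 C9 aldehyde
Conditions: Dess–Martin periodinane, pyridine, CH2Cl2, 0 °C
Reagents that add atoms: none
Why: Buffered Dess–Martin oxidation gives the aldehyde without epimerising C10 or opening the epoxide.

Step 22
Reactants: 26 C9 aldehyde
Product: 27 key-step precursor, (1S,2R,3S,9S,10R,11R,12R,14S,15R)-epoxy alcohol mesylate (free C9–OH, methallyl, C4–OBn, C11–OBn, C16–OMs)
Conditions: (−)-Ipc2B(methallyl) [pre-formed from (−)-Ipc2BOMe and methallylmagnesium chloride], Et2O, −78 °C; work-up aq. NaOAc, 30% H2O2, 0 °C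
Reagents that add atoms: (−)-B-methallyldiisopinocampheylborane, C=C(C)CB([C@@H]1C[C@@H]2C[C@H]([C@H]1C)C2(C)C)[C@@H]1C[C@@H]2C[C@H]([C@H]1C)C2(C)C
Why: Brown methallylation through a closed chair transition state: the (+)-α-pinene-derived reagent should add to the Si face to give 9S, overriding the small substrate bias (both α-branches are ring methines), and the buffered work-up leaves epoxide and mesylate intact.

Step 23
Reactants: 27 key-step precursor
Product: 29 tricyclic bis-ether, (1S,2S,3S,9S,10R,11R,12R,14S,15R), with C9 methallyl, C4–OBn and C11–OBn, via sodium C3 alkoxide of the tetrahydrofuran mesylate 28 (not isolated)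
Conditions: NaH (3 equiv), THF–DMF (5:1), 0 → 45 °C
Reagents that add atoms: sodium hydride (sodium counter-ion of 28 only), [Na+].[H-]
Why: NaH deprotonates the C9 hydroxyl, the alkoxide attacks the epoxide at the secondary carbon C2 anti to the epoxide C–O bond (5-exo-tet, closing the tetrahydrofuran O–C2–C1–C10–C9), and the liberated tertiary C3 alkoxide 28 then displaces the primary C16 mesylate (7-exo-tet, closing the oxepane O–C3–C2–C1–C14–C15–C16). The closest known reactions are the base-mediated 5-exo cyclisation of γ,δ-epoxy alcohols and the intramolecular Williamson etherification of a hydroxy sulfonate, here run as one alkoxide relay. The only stereocentre that changes is C2, inverted (2R to 2S) because the attack is SN2, while C3 keeps its configuration because its C–O bond is never broken; both are therefore dictated by the (2R,3S)-epoxide, and C9 is untouched. The step needs attack at C2 rather than at fully substituted C3 (5-exo versus 6-endo), epoxide opening before any direct attack on the mesylate, and substitution rather than elimination at C16. Basic, non-Lewis-acidic conditions and the smaller ring should secure the first, the cis C1/C10 arms place O9 behind C2 so that the 5-exo opening outruns a seven-membered displacement, and the equatorial C14 arm holds primary C16 next to the new C3 alkoxide. Benzyl ethers on O4 and O11 cannot migrate to either alkoxide and stop O11, which is also 1,3-cis to the epoxide arm, from competing as a nucleophile.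

Step 24
Reactants: 29 tricyclic bis-ether
Product: 30 tricyclic C4,C11-diol
Conditions: LiDBB, THF, −78 °C; then H2O
Reagents that add atoms: none
Why: Single-electron reductive cleavage of both benzylic C–O bonds should free O4 and O11 in one operation, while the isolated 1,1-disubstituted alkene and the saturated ring ethers are not reduced.

Step 25
Reactants: 30 tricyclic C4,C11-diol
Product: 31 tricyclic C4 aldehyde with free C11–OH
Conditions: TEMPO (cat.), PhI(OAc)2, CH2Cl2, rt
Reagents that add atoms: none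
Why: Oxoammonium (TEMPO) oxidation is selective for the primary C4 alcohol over the doubly flanked secondary C11 alcohol, and the aldehyde has no α-hydrogen to epimerise.

Step 26
Reactants: 31 tricyclic C4 aldehyde with free C11–OH
Product: 32 tricyclic C4 aldehyde C11 acetate
Conditions: Ac2O, DMAP (cat.), pyridine, rt
Reagents that add atoms: acetic anhydride, CC(=O)OC(C)=O
Why: DMAP-catalysed acetylation installs the C11 acetate of the target now, because all later steps are non-basic and non-nucleophilic.

Step 27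
Reactants: 32 tricyclic C4 aldehyde C11 acetate
Product: 33 (4R)-homoallylic alcohol (C4–OH, C5H2–C6H=CH2)
Conditions: (+)-Ipc2B(allyl), Et2O, −78 °C; work-up aq. NaOAc, 30% H2O2, 0 °C
Reagents that add atoms: (+)-B-allyldiisopinocampheylborane, C=CCB([C@H]1C[C@H]2C[C@@H]([C@@H]1C)C2(C)C)[C@H]1C[C@H]2C[C@@H]([C@@H]1C)C2(C)C
Why: Brown allylation with the (−)-α-pinene-derived reagent should add to the Re face of the α-alkoxy aldehyde to set 4R by reagent control (the sense that α-chelation would also give) and brings in C5 and C6 without touching the acetate.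

Step 28
Reactants: 33 (4R)-homoallylic alcohol
Product: 34 (4R)-octanoate diene
Conditions: n-C7H15COCl, DMAP, pyridine, CH2Cl2, 0 °C → rt
Reagents that add atoms: octanoyl chloride, CCCCCCCC(=O)Cl
Why: DMAP-catalysed acylation of the only free hydroxyl installs the C4 octanoate with retention.

Step 29
Reactants: 34 (4R)-octanoate diene
Product: 35 tetracyclic (6Z)-oxonene [C6=C7(CH3)]
Conditions: Hoveyda–Grubbs II (15 mol%), toluene (1 mM), 80 °C
Reagents that add atoms: none
Why: Ring-closing metathesis between the terminal alkene and the methallyl group should close the oxonane at C6=C7 with loss of ethene, the cis C2/C9 arms on the tetrahydrofuran pre-organising the chain and the ring size enforcing Z geometry.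

Step 30
Reactants: 35 tetracyclic (6Z)-oxonene
Product: 38 asbestinin 16, via C6 allylic hydroperoxide 36 (not isolated), via C6 peroxyacetate 37 (not isolated)
Conditions: O2, TPP (cat.), visible light, Ac2O, pyridine, DMAP (cat.), CH2Cl2, 0 °C → rt
Reagents that add atoms: dioxygen, O=O; acetic anhydride (acetyl of 37 only), CC(=O)OC(C)=O
Why: Schenck ene reaction of singlet oxygen followed by Kornblum–DeLaMare dehydration of the acetylated secondary hydroperoxide: oxygen should add at C6 with hydrogen taken from the freely rotating C19 methyl (the ring allylic C–H bonds of a medium-ring Z-alkene lie near the alkene plane), giving the C6 ketone and the C7 exocyclic methylene in one flask.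

**Compound list**

1 | (R)-4-benzyl-1,3-oxazolidin-2-one | O=C1OC[C@@H](Cc2ccccc2)N1 | starting material
2 | diethylphosphonoacetic acid | CCOP(=O)(OCC)CC(=O)O | starting material
3 | (R)-4-benzyl-3-[(diethoxyphosphoryl)acetyl]-1,3-oxazolidin-2-one | CCOP(=O)(OCC)CC(=O)N1[C@H](Cc2ccccc2)COC1=O | intermediate
4 | methyl (S)-3-hydroxy-2-methylpropanoate | COC(=O)[C@@H](C)CO | starting material
5 | methyl (S)-3-(TBDPS-oxy)-2-methylpropanoate | COC(=O)[C@@H](C)CO[Si](c1ccccc1)(c2ccccc2)C(C)(C)C | intermediate
6 | (S)-3-(TBDPS-oxy)-2-methylpropanal | O=C[C@@H](C)CO[Si](c1ccccc1)(c2ccccc2)C(C)(C)C | intermediate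
7 | (R)-4-benzyl-3-[(2E,4R)-4-methyl-5-(TBDPS-oxy)pent-2-enoyl]-1,3-oxazolidin-2-one | O=C(/C=C/[C@@H](C)CO[Si](c1ccccc1)(c2ccccc2)C(C)(C)C)N3[C@H](Cc4ccccc4)COC3=O | intermediate
8 | methacrolein | CC(=C)C=O | starting material
9 | ethyl (2E)-4-methylpenta-2,4-dienoate | CCOC(=O)/C=C/C(C)=C | intermediate
10 | (2E)-4-methylpenta-2,4-dien-1-ol | OC/C=C/C(C)=C | intermediate
11 | (2E)-4-methylpenta-2,4-dien-1-yl 4-methoxybenzyl ether | COc1ccc(COC/C=C/C(C)=C)cc1 | intermediate
12 | cyclohexene imide: C11=C12(CH3), C1–C(=O)–[(R)-4-benzyloxazolidinone], C10–CH2OPMB cis and C14–[(R)-CH(CH3)CH2OTBDPS] trans to the C1 acyl group | COc1ccc(COC[C@@H]2C=C(C)C[C@@H]([C@@H](C)CO[Si](c3ccccc3)(c4ccccc4)C(C)(C)C)[C@@H]2C(=O)N5[C@H](Cc6ccccc6)COC5=O)cc1 | intermediate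
13 | cyclohexene C2 alcohol (C1–CH2OH, otherwise as 12) | COc1ccc(COC[C@@H]2C=C(C)C[C@@H]([C@@H](C)CO[Si](c3ccccc3)(c4ccccc4)C(C)(C)C)[C@@H]2CO)cc1 | intermediate
14 | C11 alkylborane (BH2 at C11 trans to the C10 arm; O2 as O–BH2) | COc1ccc(COC[C@@H]2[C@@H](B)[C@H](C)C[C@@H]([C@@H](C)CO[Si](c3ccccc3)(c4ccccc4)C(C)(C)C)[C@@H]2COB)cc1 | intermediate (not isolated)
15 | C2,C11-diol (C12 methyl cis to the C10 arm; C11–OH trans to both) | COc1ccc(COC[C@@H]2[C@@H](O)[C@H](C)C[C@@H]([C@@H](C)CO[Si](c3ccccc3)(c4ccccc4)C(C)(C)C)[C@@H]2CO)cc1 | intermediate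
16 | C11-keto C2-aldehyde | COc1ccc(COC[C@@H]2C(=O)[C@H](C)C[C@@H]([C@@H](C)CO[Si](c3ccccc3)(c4ccccc4)C(C)(C)C)[C@@H]2C=O)cc1 | intermediate
17 | C11-keto methyl (Z)-enoate (C1–CH=C(CH3)CO2Me) | COc1ccc(COC[C@@H]2C(=O)[C@H](C)C[C@@H]([C@@H](C)CO[Si](c3ccccc3)(c4ccccc4)C(C)(C)C)[C@@H]2/C=C(/C)C(=O)OC)cc1 | intermediate
18 | C11 alcohol (OH, C10 arm and C12 methyl all cis), Z-enoate | COc1ccc(COC[C@@H]2[C@H](O)[C@H](C)C[C@@H]([C@@H](C)CO[Si](c3ccccc3)(c4ccccc4)C(C)(C)C)[C@@H]2/C=C(/C)C(=O)OC)cc1 | intermediate
19 | C11 benzyl ether, Z-enoate | COc1ccc(COC[C@@H]2[C@H](OCc7ccccc7)[C@H](C)C[C@@H]([C@@H](C)CO[Si](c3ccccc3)(c4ccccc4)C(C)(C)C)[C@@H]2/C=C(/C)C(=O)OC)cc1 | intermediate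
20 | Z-allylic alcohol (C1–CH=C(CH3)CH2OH) | COc1ccc(COC[C@@H]2[C@H](OCc7ccccc7)[C@H](C)C[C@@H]([C@@H](C)CO[Si](c3ccccc3)(c4ccccc4)C(C)(C)C)[C@@H]2/C=C(/C)CO)cc1 | intermediate
21 | (2R,3S)-epoxy alcohol | COc1ccc(COC[C@@H]2[C@H](OCc7ccccc7)[C@H](C)C[C@@H]([C@@H](C)CO[Si](c3ccccc3)(c4ccccc4)C(C)(C)C)[C@@H]2[C@H]5O[C@@]5(C)CO)cc1 | intermediate
22 | fully protected epoxide (C4–OBn, C11–OBn, C9–OPMB, C16–OTBDPS) | COc1ccc(COC[C@@H]2[C@H](OCc7ccccc7)[C@H](C)C[C@@H]([C@@H](C)CO[Si](c3ccccc3)(c4ccccc4)C(C)(C)C)[C@@H]2[C@H]5O[C@@]5(C)COCc6ccccc6)cc1 | intermediate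
23 | C16 primary alcohol | COc1ccc(COC[C@@H]2[C@H](OCc7ccccc7)[C@H](C)C[C@@H]([C@@H](C)CO)[C@@H]2[C@H]5O[C@@]5(C)COCc6ccccc6)cc1 | intermediate
24 | C16 mesylate | COc1ccc(COC[C@@H]2[C@H](OCc7ccccc7)[C@H](C)C[C@@H]([C@@H](C)COS(C)(=O)=O)[C@@H]2[C@H]5O[C@@]5(C)COCc6ccccc6)cc1 | intermediate
25 | C9 primary alcohol | OC[C@@H]1[C@H](OCc2ccccc2)[C@H](C)C[C@@H]([C@@H](C)COS(C)(=O)=O)[C@@H]1[C@H]3O[C@@]3(C)COCc4ccccc4 | intermediate
26 | C9 aldehyde | O=C[C@@H]1[C@H](OCc2ccccc2)[C@H](C)C[C@@H]([C@@H](C)COS(C)(=O)=O)[C@@H]1[C@H]3O[C@@]3(C)COCc4ccccc4 | intermediate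
27 | key-step precursor: (1S,2R,3S,9S,10R,11R,12R,14S,15R) monocyclic epoxy alcohol mesylate | C=C(C)C[C@H](O)[C@@H]1[C@H](OCc2ccccc2)[C@H](C)C[C@@H]([C@@H](C)COS(C)(=O)=O)[C@@H]1[C@H]3O[C@@]3(C)COCc4ccccc4 | intermediate
28 | sodium C3 alkoxide of the tetrahydrofuran mesylate | [Na+].C=C(C)C[C@@H]2O[C@H]([C@@](C)([O-])COCc1ccccc1)[C@H]3[C@@H](C[C@@H](C)[C@@H](OCc4ccccc4)[C@H]32)[C@@H](C)COS(C)(=O)=O | intermediate (not isolated)
29 | tricyclic bis-ether, (1S,2S,3S,9S,10R,11R,12R,14S,15R), C4–OBn, C11–OBn, C9 methallyl | C=C(C)C[C@@H]2O[C@H]3[C@H]4[C@@H](C[C@@H](C)[C@@H](OCc5ccccc5)[C@H]42)[C@@H](C)CO[C@@]3(C)COCc1ccccc1 | intermediate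
30 | tricyclic C4,C11-diol | C=C(C)C[C@@H]2O[C@H]3[C@H]4[C@@H](C[C@@H](C)[C@@H](O)[C@H]42)[C@@H](C)CO[C@@]3(C)CO | intermediate
31 | tricyclic C4 aldehyde with free C11–OH | C=C(C)C[C@@H]2O[C@H]3[C@H]4[C@@H](C[C@@H](C)[C@@H](O)[C@H]42)[C@@H](C)CO[C@@]3(C)C=O | intermediate
32 | tricyclic C4 aldehyde C11 acetate | C=C(C)C[C@@H]2O[C@H]3[C@H]4[C@@H](C[C@@H](C)[C@@H](OC(C)=O)[C@H]42)[C@@H](C)CO[C@@]3(C)C=O | intermediate
33 | (4R)-homoallylic alcohol | C=C(C)C[C@@H]2O[C@H]3[C@H]4[C@@H](C[C@@H](C)[C@@H](OC(C)=O)[C@H]42)[C@@H](C)CO[C@@]3(C)[C@H](O)CC=C | intermediate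
34 | (4R)-octanoate diene | C=C(C)C[C@@H]2O[C@H]3[C@H]4[C@@H](C[C@@H](C)[C@@H](OC(C)=O)[C@H]42)[C@@H](C)CO[C@@]3(C)[C@H](OC(=O)CCCCCCC)CC=C | intermediate
35 | tetracyclic (6Z)-oxonene, C7–CH3 | C/C1=C/C[C@@H](OC(=O)CCCCCCC)[C@]2(C)OC[C@H](C)[C@@H]3C[C@@H](C)[C@@H](OC(C)=O)[C@@H]4[C@H]3[C@@H]2O[C@H]4C1 | intermediate
36 | C6 allylic hydroperoxide with C7 exocyclic methylene (C6 epimers) | C=C1C[C@@H]2O[C@H]3[C@H]4[C@@H](C[C@@H](C)[C@@H](OC(C)=O)[C@H]42)[C@@H](C)CO[C@@]3(C)[C@H](OC(=O)CCCCCCC)CC1OO | intermediate (not isolated)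
37 | C6 peroxyacetate (C6 epimers) | C=C1C[C@@H]2O[C@H]3[C@H]4[C@@H](C[C@@H](C)[C@@H](OC(C)=O)[C@H]42)[C@@H](C)CO[C@@]3(C)[C@H](OC(=O)CCCCCCC)CC1OOC(C)=O | intermediate (not isolated)
38 | asbestinin 16, (1S,2S,3S,4R,9S,10R,11R,12R,14S,15R) | C=C1C[C@@H]2O[C@H]3[C@H]4[C@@H](C[C@@H](C)[C@@H](OC(C)=O)[C@H]42)[C@@H](C)CO[C@@]3(C)[C@H](OC(=O)CCCCCCC)CC1=O | target

**Count.** Total steps: 30. Longest linear sequence: 26 steps (from 4: steps 2–4 and 8–30); side branches are step 1 and steps 5–7.

**Steps most likely to fail**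

Step 23. The second closure may stall: a hindered tertiary alkoxide must form a seven-membered ring at a β-branched primary carbon, so elimination of methanesulfonate or base-induced decomposition of the mesylate may compete. The fallback separates the two closures and replaces alkoxide displacement by electrophilic activation. Setting out from 27, NaH in THF at 0 °C with quench as soon as the epoxide is consumed should give the tetrahydrofuran tertiary alcohol mesylate F1. Finkelstein exchange (NaI, acetone, reflux) should give the primary iodide F2. Silver triflate with 2,6-di-tert-butyl-4-methylpyridine in CH2Cl2 should then close the oxepane by silver-assisted etherification, returning to the route at 29.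

Step 29. Initiation at the 1,1-disubstituted alkene may be slow, and intermolecular metathesis may outrun closure of the nine-membered ring. The fallback closes the same C6=C7 bond by carbonyl coupling. Setting out from 34, ozonolysis (O3, CH2Cl2, −78 °C; PPh3) should give the C7 methyl ketone C6 aldehyde F3. McMurry coupling (TiCl3(DME)1.5, Zn–Cu, DME, reflux, slow addition) should return to the route at 35.

Step 30. The ene reaction may abstract hydrogen from C5 or C8 instead of the C19 methyl, and the β-octanoate may be lost by elimination during dehydration. The fallback builds the enone by epoxide rearrangement. Setting out from 35, mCPBA (CH2Cl2, NaHCO3) should give the 6,7-epoxide F4. TMSOTf/2,6-lutidine followed by DBU (opening at tertiary C7, proton loss from the methyl) should give the C6 trimethylsilyl ether with C7 exocyclic methylene F5. Buffered HF·pyridine should give the allylic alcohol F6, and Dess–Martin oxidation should return to the route at 38.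

**Further compounds**

F1 | step 23 | tetrahydrofuran tertiary alcohol mesylate (neutral form of 28) | C=C(C)C[C@@H]2O[C@H]([C@@](C)(O)COCc1ccccc1)[C@H]3[C@@H](C[C@@H](C)[C@@H](OCc4ccccc4)[C@H]32)[C@@H](C)COS(C)(=O)=O
F2 | step 23 | tetrahydrofuran tertiary alcohol C16 iodide | C=C(C)C[C@@H]2O[C@H]([C@@](C)(O)COCc1ccccc1)[C@H]3[C@@H](C[C@@H](C)[C@@H](OCc4ccccc4)[C@H]32)[C@@H](C)CI
F3 | step 29 | C7 methyl ketone C6 aldehyde | CC(=O)C[C@@H]2O[C@H]3[C@H]4[C@@H](C[C@@H](C)[C@@H](OC(C)=O)[C@H]42)[C@@H](C)CO[C@@]3(C)[C@H](OC(=O)CCCCCCC)CC=O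
F4 | step 30 | 6,7-epoxide of 35 (epoxide face not controlled) | CC15OC5C[C@@H](OC(=O)CCCCCCC)[C@]2(C)OC[C@H](C)[C@@H]3C[C@@H](C)[C@@H](OC(C)=O)[C@@H]4[C@H]3[C@@H]2O[C@H]4C1
F5 | step 30 | C6 trimethylsilyl ether with C7 exocyclic methylene (C6 not controlled) | C=C1C[C@@H]2O[C@H]3[C@H]4[C@@H](C[C@@H](C)[C@@H](OC(C)=O)[C@H]42)[C@@H](C)CO[C@@]3(C)[C@H](OC(=O)CCCCCCC)CC1O[Si](C)(C)C
F6 | step 30 | C6 allylic alcohol with C7 exocyclic methylene (C6 not controlled) | C=C1C[C@@H]2O[C@H]3[C@H]4[C@@H](C[C@@H](C)[C@@H](OC(C)=O)[C@H]42)[C@@H](C)CO[C@@]3(C)[C@H](OC(=O)CCCCCCC)CC1O
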